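Burkinabin A is the 3,4-di-O-vanilloyl ester of (−)-quinic acid; it is traced back to a bis-aroylated, 1-O-benzylated 1,5-quinide by hydrogenolysis of three benzyl groups and acid hydrolysis of a γ-lactone that is not part of the target.
Enabling feature: on the cyclohexane ring the C1 carboxyl and the C5 hydroxyl are cis-1,3, so they can be tied into a 6-oxabicyclo[3.2.1]octan-7-one; this temporary lactone masks the two oxygens that stay unacylated (O-5 and the carboxyl), shields one face of the carbocycle and leaves O-3/O-4, the two oxygens to be acylated, as the only diol.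
Key disconnection: the C3–C4 bond of the carbocycle, made by ring-closing metathesis of a cis-3-allyl-5-vinyl-γ-butyrolactone (three-carbon bridge closed over the lactone) and dihydroxylated in the same flask from the exo face, which sets C3 and C4.
The diene comes from (R)-5-(hydroxymethyl)butyrolactone (source of C5): enolate allylation, stereoconvergent enolate hydroxylation anti to the C5 substituent (quaternary C1), O-benzylation, and conversion of CH2OTr into the vinyl group.
Ring order: lactone ring (bought, temporary), then the cyclohexane ring (key step, the only ring of the target skeleton that is built); the two arene rings arrive intact with the acid chloride and the lactone is opened at the end.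

Key step: step 8

Remark: locants C1–C6 and O-1 to O-5 follow quinic acid numbering with O-3 cis and O-5 trans to O-4 (O-5 is the hydroxyl that lactonises with the C1 carboxyl; this γ-lactone is called 1,5-quinide); the target carries its esters on O-3 and O-4 and has the configuration of (−)-quinic acid.

Step 1
Reactants: 1 (R)-5-(hydroxymethyl)dihydrofuran-2(3H)-one
Product: 2 (R)-5-[(trityloxy)methyl]dihydrofuran-2(3H)-one
Conditions: TrCl, pyridine, DMAP (cat.), CH2Cl2, rt
Reagents that add atoms: trityl chloride ClC(c1ccccc1)(c1ccccc1)c1ccccc1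
Why: Tritylation of the primary alcohol (SN1-type etherification through the trityl cation) installs the bulky group that will shield one face of the lactone enolate, and the C5 stereocenter is not touched.

Step 2
Reactants: 2 (R)-5-[(trityloxy)methyl]dihydrofuran-2(3H)-one
Product: 4 (3S,5R)-3-allyl-5-[(trityloxy)methyl]dihydrofuran-2(3H)-one, via lithium enolate 3 (not isolated)
Conditions: LiN(i-Pr)2, THF, −78 °C; then allyl bromide, DMPU, −78 to −40 °C
Reagents that add atoms: allyl bromide C=CCBr
Why: Enolate alkylation of the lithium lactone enolate should take place on the face opposite the trityloxymethyl group (1,3-induction across the five-membered ring) to give mainly the trans product, whose C3 configuration is of no consequence because it is erased in step 3.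

Step 3
Reactants: 4 (3S,5R)-3-allyl-5-[(trityloxy)methyl]dihydrofuran-2(3H)-one
Product: 6 (3S,5R)-3-allyl-3-hydroxy-5-[(trityloxy)methyl]dihydrofuran-2(3H)-one, via potassium enolate 5 (not isolated)
Conditions: KN(SiMe3)2, THF, −78 °C; then 2-(phenylsulfonyl)-3-phenyloxaziridine, −78 °C; aqueous work-up
Reagents that add atoms: 2-(phenylsulfonyl)-3-phenyloxaziridine (Davis oxaziridine) O=S(=O)(N1OC1c1ccccc1)c1ccccc1
Why: Electrophilic enolate hydroxylation (Davis oxidation) of the planar tetrasubstituted enolate should deliver oxygen anti to the C5 trityloxymethyl group, so that both C3 epimers of 4 converge on one quaternary carbinol (the future C1) with the allyl group cis to the C5 substituent.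

Step 4
Reactants: 6 (3S,5R)-3-allyl-3-hydroxy-5-[(trityloxy)methyl]dihydrofuran-2(3H)-one
Product: 7 (3S,5R)-3-allyl-3-(benzyloxy)-5-[(trityloxy)methyl]dihydrofuran-2(3H)-one
Conditions: NaH, BnBr, n-Bu4NI (cat.), DMF, 0 °C to rt
Reagents that add atoms: benzyl bromide BrCc1ccccc1
Why: Williamson etherification of the tertiary alkoxide masks O-1, the accessible bridgehead hydroxyl that would otherwise compete with the axial O-4 in the later acylation, and no stereocenter is affected.

Step 5
Reactants: 7 (3S,5R)-3-allyl-3-(benzyloxy)-5-[(trityloxy)methyl]dihydrofuran-2(3H)-one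
Product: 8 (3S,5R)-3-allyl-3-(benzyloxy)-5-(hydroxymethyl)dihydrofuran-2(3H)-one
Conditions: camphorsulfonic acid (cat.), MeOH–CH2Cl2 (1:1), rt
Reagents that add atoms: none
Why: Acid-catalysed solvolysis of the trityl ether (SN1, the trityl cation being trapped by methanol) should free the primary alcohol while the benzyl ether, the alkene and the γ-lactone persist.

Step 6
Reactants: 8 (3S,5R)-3-allyl-3-(benzyloxy)-5-(hydroxymethyl)dihydrofuran-2(3H)-one
Product: 9 (2R,4S)-4-allyl-4-(benzyloxy)-5-oxotetrahydrofuran-2-carbaldehyde
Conditions: Dess–Martin periodinane, CH2Cl2, rt; used crude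
Reagents that add atoms: none
Why: Dess–Martin oxidation converts the primary alcohol into the aldehyde (the future C4) under non-basic conditions that should leave the adjacent oxygen-bearing C5 stereocenter intact.

Step 7
Reactants: 9 (2R,4S)-4-allyl-4-(benzyloxy)-5-oxotetrahydrofuran-2-carbaldehyde
Product: 10 (3S,5R)-3-allyl-3-(benzyloxy)-5-vinyldihydrofuran-2(3H)-one
Conditions: Ph3PCH3Br, KN(SiMe3)2, THF, 0 °C; then 9, −78 to 0 °C
Reagents that add atoms: methyltriphenylphosphonium bromide C[P+](c1ccccc1)(c1ccccc1)c1ccccc1.[Br-]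
Why: Wittig methylenation at low temperature should turn the aldehyde into the vinyl arm faster than C5 can epimerise, and a molecule that did epimerise could not close in step 8.

Step 8
Reactants: 10 (3S,5R)-3-allyl-3-(benzyloxy)-5-vinyldihydrofuran-2(3H)-one
Product: 12 1-O-benzyl-1,5-quinide [(1S,3R,4R,5R)-1-(benzyloxy)-3,4-dihydroxy-6-oxabicyclo[3.2.1]octan-7-one], via bicyclic alkene 11 (not isolated)
Conditions: RuCl2(=CHPh)(H2IMes)(PCy3) (second-generation Grubbs catalyst, 5 mol %), CH2Cl2 (5 mM), 40 °C; then solvent switch to acetone–H2O (4:1), NMO, OsO4 (2 mol %), rt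
Reagents that add atoms: N-methylmorpholine N-oxide C[N+]1([O-])CCOCC1; water O; osmium tetroxide (catalytic carrier of both oxygens) O=[Os](=O)(=O)=O
Why: The ruthenium alkylidene loads on the unhindered allyl arm of 10 and closes onto the C5 vinyl arm through a ruthenacyclobutane with loss of ethylene (ring-closing metathesis), after which OsO4 adds to the new C3=C4 bond by [3+2] cycloaddition and is turned over by NMO (Upjohn dihydroxylation). The closest known reaction types are metathesis closures of bicyclo[3.2.1]octene frameworks from cis-1,3-dialkenyl five-membered rings and the exo-selective osmylation of 6-oxabicyclo[3.2.1]oct-3-en-7-ones. The six-membered carbocycle is closed at C3=C4 as the three-carbon bridge over C1 and C5 of the γ-lactone, a closure of low strain that is driven by ethylene release and helped by the fully substituted C1. C3 and C4 are set by the lactone bridge (ring oxygen and carbonyl carbon), which covers the endo face so that both hydroxyls enter syn from the exo face, O-3 cis to O-4 and O-4 trans to the lactone oxygen on C5, as in quinic acid. The step needs closure to beat oligomerisation and one alkene face to be chosen: high dilution and the cis placement of the two arms secure the first (a C1 or C5 epimer cannot reach across the ring and is filtered out), the bicycle secures the second. One operation thus gives the carbocycle, two stereocenters and exactly the diol that is to be acylated, while O-1, O-5 and the carboxyl stay masked.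

Step 9
Reactants: 13 4-(benzyloxy)-3-methoxybenzoic acid
Product: 14 4-(benzyloxy)-3-methoxybenzoyl chloride
Conditions: (COCl)2, DMF (cat.), CH2Cl2, 0 °C to rt; evaporated and used crude
Reagents that add atoms: oxalyl chloride ClC(=O)C(Cl)=O
Why: Acid chloride formation through the Vilsmeier-type chloroiminium species activates the benzyl-protected vanillic acid, the aryl benzyl ether being inert.

Step 10
Reactants: 12 1-O-benzyl-1,5-quinide; 14 4-(benzyloxy)-3-methoxybenzoyl chloride (about 3 equiv)
Product: 15 1-O-benzyl-3,4-bis-O-[4-(benzyloxy)-3-methoxybenzoyl]-1,5-quinide [(1R,3R,4R,5R)-1-(benzyloxy)-7-oxo-6-oxabicyclo[3.2.1]octane-3,4-diyl bis[4-(benzyloxy)-3-methoxybenzoate]]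
Conditions: pyridine, DMAP, CH2Cl2, 0 to 40 °C
Reagents that add atoms: none
Why: DMAP-catalysed acylation (nucleophilic catalysis through the acylpyridinium ion) should esterify the only free hydroxyls, the equatorial O-3 and the axial O-4, with retention at both carbinol centres.

Step 11
Reactants: 15 1-O-benzyl-3,4-bis-O-[4-(benzyloxy)-3-methoxybenzoyl]-1,5-quinide
Product: 16 1-O-benzyl-3,4-bis-O-[4-(benzyloxy)-3-methoxybenzoyl]quinic acid [(1R,3R,4S,5R)-1-(benzyloxy)-3,4-bis{[4-(benzyloxy)-3-methoxybenzoyl]oxy}-5-hydroxycyclohexane-1-carboxylic acid]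
Conditions: 2 M aq. HCl–THF (1:3), rt
Reagents that add atoms: water O
Why: Acid-catalysed acyl–oxygen hydrolysis should open the strained bridged γ-lactone well before the two hindered aryl esters react, freeing O-5 and the C1 carboxyl without touching a stereocenter, while the acidic medium disfavours O-4 to O-5 acyl migration.

Step 12
Reactants: 16 1-O-benzyl-3,4-bis-O-[4-(benzyloxy)-3-methoxybenzoyl]quinic acid
Product: 17 burkinabin A [(1R,3R,4S,5R)-1,5-dihydroxy-3,4-bis[(4-hydroxy-3-methoxybenzoyl)oxy]cyclohexane-1-carboxylic acid]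
Conditions: H2 (1 atm), Pd/C, EtOAc–THF, rt
Reagents that add atoms: none
Why: Heterogeneous hydrogenolysis of the three benzyl ethers (two phenolic, one tertiary alkyl) under neutral conditions should release the target without acyl migration, the benzoate esters being inert to H2 over Pd/C.

Compound list
1 | (R)-5-(hydroxymethyl)dihydrofuran-2(3H)-one | OC[C@H]1CCC(=O)O1 | starting material
2 | (R)-5-[(trityloxy)methyl]dihydrofuran-2(3H)-one | C(c1ccccc1)(c1ccccc1)(c1ccccc1)OC[C@H]1CCC(=O)O1 | intermediate
3 | lithium enolate of 2, lithium (R)-5-[(trityloxy)methyl]-4,5-dihydrofuran-2-olate | C(c1ccccc1)(c1ccccc1)(c1ccccc1)OC[C@H]1CC=C([O-])O1.[Li+] | intermediate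
4 | (3S,5R)-3-allyl-5-[(trityloxy)methyl]dihydrofuran-2(3H)-one (allyl trans to the C5 substituent) | C(c1ccccc1)(c1ccccc1)(c1ccccc1)OC[C@H]1C[C@H](CC=C)C(=O)O1 | intermediate
5 | potassium enolate of 4, potassium (R)-3-allyl-5-[(trityloxy)methyl]-4,5-dihydrofuran-2-olate | C(c1ccccc1)(c1ccccc1)(c1ccccc1)OC[C@H]1CC(CC=C)=C([O-])O1.[K+] | intermediate
6 | (3S,5R)-3-allyl-3-hydroxy-5-[(trityloxy)methyl]dihydrofuran-2(3H)-one (allyl cis to the C5 substituent) | C(c1ccccc1)(c1ccccc1)(c1ccccc1)OC[C@H]1C[C@](O)(C(=O)O1)CC=C | intermediate
7 | (3S,5R)-3-allyl-3-(benzyloxy)-5-[(trityloxy)methyl]dihydrofuran-2(3H)-one | C(c1ccccc1)(c1ccccc1)(c1ccccc1)OC[C@H]1C[C@](OCc2ccccc2)(C(=O)O1)CC=C | intermediate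
8 | (3S,5R)-3-allyl-3-(benzyloxy)-5-(hydroxymethyl)dihydrofuran-2(3H)-one | OC[C@H]1C[C@](OCc2ccccc2)(C(=O)O1)CC=C | intermediate
9 | (2R,4S)-4-allyl-4-(benzyloxy)-5-oxotetrahydrofuran-2-carbaldehyde | O=C[C@H]1C[C@](OCc2ccccc2)(C(=O)O1)CC=C | intermediate
10 | (3S,5R)-3-allyl-3-(benzyloxy)-5-vinyldihydrofuran-2(3H)-one | C=C[C@H]1C[C@](OCc2ccccc2)(C(=O)O1)CC=C | intermediate
11 | (1S,5R)-1-(benzyloxy)-6-oxabicyclo[3.2.1]oct-3-en-7-one | C1=C[C@H]2C[C@](OCc3ccccc3)(C(=O)O2)C1 | intermediate
12 | 1-O-benzyl-1,5-quinide, (1S,3R,4R,5R)-1-(benzyloxy)-3,4-dihydroxy-6-oxabicyclo[3.2.1]octan-7-one | O[C@H]1[C@H]2C[C@](OCc3ccccc3)(C(=O)O2)C[C@H]1O | intermediate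
13 | 4-(benzyloxy)-3-methoxybenzoic acid | COc1cc(C(=O)O)ccc1OCc1ccccc1 | starting material
14 | 4-(benzyloxy)-3-methoxybenzoyl chloride | COc1cc(C(Cl)=O)ccc1OCc1ccccc1 | intermediate
15 | 1-O-benzyl-3,4-bis-O-[4-(benzyloxy)-3-methoxybenzoyl]-1,5-quinide | COc1cc(ccc1OCc1ccccc1)C(=O)O[C@H]1[C@H]2C[C@](OCc3ccccc3)(C(=O)O2)C[C@H]1OC(=O)c1ccc(OCc2ccccc2)c(OC)c1 | intermediate
16 | 1-O-benzyl-3,4-bis-O-[4-(benzyloxy)-3-methoxybenzoyl]quinic acid | COc1cc(ccc1OCc1ccccc1)C(=O)O[C@H]1[C@H](O)C[C@](OCc2ccccc2)(C(=O)O)C[C@H]1OC(=O)c1ccc(OCc2ccccc2)c(OC)c1 | intermediate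
17 | burkinabin A, 3,4-di-O-vanilloylquinic acid | COc1cc(C(=O)O[C@H]2[C@H](O)C[C@](O)(C(=O)O)C[C@H]2OC(=O)c2ccc(O)c(OC)c2)ccc1O | target

Total step count: 12. Longest linear sequence: 11 steps (steps 1–8 and 10–12; step 9 is a one-step side branch).

Steps most likely to fail

Step 8. Intermolecular metathesis (oligomerisation) may outrun closure of the bridged ring, or the vinyl arm next to the lactone oxygen may fail to engage. The fallback sets out from diene 10 and builds the C3–C4 bond in another way. Ozonolysis of both terminal alkenes (O3, CH2Cl2–MeOH, −78 °C; Me2S) should give the dialdehyde (2R,4R)-4-(benzyloxy)-5-oxo-4-(2-oxoethyl)oxolane-2-carbaldehyde F1. An intramolecular pinacol coupling of this 1,6-dialdehyde (SmI2, t-BuOH, THF, −78 °C) should then close the carbocycle; this reaction type is known to give cis-cyclohexane-1,2-diols anti to an α-oxygen substituent, and here the lactone bridge again dictates the exo diol. It should deliver 12 directly, where the route is rejoined.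

Step 7. The basic ylide may epimerise C5 of the α-oxygenated aldehyde or add to the lactone carbonyl. The fallback sets out from aldehyde 9 and replaces the Wittig reaction by a two-stage Peterson olefination. The weakly basic organocerium reagent from Me3SiCH2MgCl and CeCl3 (THF, −78 °C) should add to the aldehyde to give the β-hydroxysilane (3S,5R)-3-allyl-3-(benzyloxy)-5-[1-hydroxy-2-(trimethylsilyl)ethyl]dihydrofuran-2(3H)-one F2 (either carbinol epimer serves). Acid-promoted anti-elimination (cat. H2SO4, THF, rt) should then give diene 10, where the route is rejoined.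

Step 11. During the slow hydrolysis of the lipophilic tribenzyl lactone, acyl migration from O-4 to the freed O-5 or hydrolysis of an aryl ester may compete. The fallback sets out from 15 and inverts the last two operations. Hydrogenolysis (H2, Pd/C, EtOAc–THF, rt) should give 3,4-di-O-vanilloyl-1,5-quinide F3, a polar lactone that can be opened in a short, homogeneous treatment with dilute aqueous HCl in THF (or aqueous trifluoroacetic acid) to give 17 directly.

Further compounds
F1 | step 8 | (2R,4R)-4-(benzyloxy)-5-oxo-4-(2-oxoethyl)oxolane-2-carbaldehyde | O=C[C@H]1C[C@](OCc2ccccc2)(C(=O)O1)CC=O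
F2 | step 7 | (3S,5R)-3-allyl-3-(benzyloxy)-5-[1-hydroxy-2-(trimethylsilyl)ethyl]dihydrofuran-2(3H)-one (both carbinol epimers) | C[Si](C)(C)CC(O)[C@H]1C[C@](OCc2ccccc2)(C(=O)O1)CC=C
F3 | step 11 | 3,4-di-O-vanilloyl-1,5-quinide, (1R,3R,4R,5R)-1-hydroxy-7-oxo-6-oxabicyclo[3.2.1]octane-3,4-diyl bis(4-hydroxy-3-methoxybenzoate) | COc1cc(ccc1O)C(=O)O[C@H]1[C@H]2C[C@](O)(C(=O)O2)C[C@H]1OC(=O)c1ccc(O)c(OC)c1
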